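The runs were computed with constants of no real substance, noise included.

One working second was the unit the meeting agreed on: a second with the whole partner charge present and the whole catalyst charge free.

the same everywhere: starting material 0.050 M; catalyst 50 µM
- maple: partner 0.10 M; second substrate 0.010 M; protic impurity 0.022 M; temperature 40 °C; run made earlier
- Sunday's: partner 0.100 M; second substrate 0.0100 M; protic impurity 0.0150 M; at 40 °C until 2.0 min, from then on at 100 °C; time 3.0 min
- Monday's: partner 0.100 M; second substrate 0.0100 M; protic impurity 0.0150 M; temperature 40 °C; time 3.0 min
- Tuesday's: partner 0.100 M; second substrate 0.0100 M; protic impurity 0.0150 M; temperature 70 °C; time 3.0 min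
- Friday's: partner 0.100 M; second substrate 0.0100 M; protic impurity 0.0150 M; temperature 100 °C; time 3.0 min

maple run (percent of the starting material charged)

| time / s | target / % | starting material / % |
|---|---|---|
| 10.0 | 5.6 | 93.2 |
| 20.0 | 11.5 | 88.8 |

(each reading ± 0.5 percentage points)

- what is said of target includes idle complex
- the numbers in the tables scatter with a standard deviation of 0.5 percentage points
- candidate steps: starting material + partner + catalyst -> catalyst + target; second substrate + partner + catalyst -> catalyst + second product; partner -> decomposed reagent; catalyst + target <-> idle complex; partner + protic impurity -> quenched reagent
- the earlier runs do not show what temperature does; that part of a forecast is a guess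
- no earlier run changes the charge of protic impurity; that part of a forecast is a guess

1. the flask that comes out highest in amount of target, in percent of the starting material charged, or "all alike" when all lie within 1.5 percentage points (Sunday's / Monday's / Tuesday's / Friday's / all alike)
2. target at the end, in percent of the starting material charged, Sunday's
3. target at the end, in percent of the starting material charged, Monday's
4. target at the end, in percent of the starting material charged, Tuesday's
5. target at the end, in percent of the starting material charged, Friday's

The first chemist opened with the maple run. She let a be the fraction of the starting material left and w the fraction of partner left times the fraction of catalyst free. The candidate step makes target at a rate proportional to all three species, she said, so d ln a/dt = −g·w. This integrates in closed form to −ln a = g·W, where W is the time integral of w, the count of working seconds. She treated the run's last reading, 11.5% target at 20.0 s, as early enough for w to be near its opening value. From it she read 0.00611 /s as g, the working rate constant, a pseudo-first-order constant of starting material at full partner. It is a reading, and each point scatters by 0.5 percentage points. She added that it holds for 50 µM of catalyst at 40 °C.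

The second chemist pointed out that protic impurity can take 15.0% of the partner charge. He also warned that partner turned into decomposed reagent costs working seconds and gives no target. Temperature, he said, remained a guess.

My own reckoning, entered here, held w at the remaining 85.0% for Monday's 3.0 min. That gives 60.7% target for Monday's, and I gave no figure for the hot flasks.

The forecast was then tabled. It named Sunday's as highest, with Sunday's at 84%, Monday's at 56%, Tuesday's at 80% and Friday's at 72%. Its figure for Monday's stood lower than mine. Its ground for the favourite was that “late heating finishes quickly with little time for partner loss”.

The flasks gave 35.3% for Sunday's, 39.6% for Monday's, 13.3% for Tuesday's and 3.10% for Friday's, so Monday's came out highest.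

    starting material + partner + catalyst → catalyst + target (k = 1400 /M²/s, Ea = 38.0 kJ/mol)
    second substrate + partner + catalyst → catalyst + second product (k = 5100 /M²/s, Ea = 29.0 kJ/mol)
    partner → decomposed reagent (k = 0.00520 /s, Ea = 97.0 kJ/mol)
    catalyst + target ⇌ idle complex (K = 61.0 /M, k = 0.130 /M/s, Ea = 51.0 kJ/mol, ΔH = −58.0 kJ/mol)
    partner + protic impurity → quenched reagent (k = 0.330 /M/s, Ea = 65.0 kJ/mol)
    (constants at 40 °C)

Monday's 39.6% amounts to 82.4 s of working time within its 3.0 min. At the end of Monday's, partner stood at 17.8% of its charge and idle complex held 23.9% of the catalyst. Sunday's 35.3% amounts to 71.4 s of working time, counted at the 40 °C value of g. The neighbouring flask is Sunday's with 3.0 × 10⁻⁵ M of catalyst. Scaling g with the catalyst charge and keeping Sunday's working seconds gives 23.0%. The neighbouring flask itself gives 24.8% target, with partner at 0% of its charge.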